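The numbers in the tables come from a simulation for substances that don't exist; noise was put on by code.

Start from the late times. Between 15.0 h and 25.0 h the summer run makes product at 0.109 mM h⁻¹, and over the same hours the dusk run makes it at 0.150 mM h⁻¹.

| flask | solid substrate | partner | remark | time |
|---|---|---|---|---|
| summer | 12 mM | 6 mM | run made earlier |  |
| dusk | 12 mM | 24 mM | run made earlier |  |
| noon | 6 mM | 12 mM | run made earlier |  |
| flask | 12 mM | 12.0 mM |  | 20 h |

| run | time / h | product / % |
|---|---|---|
| summer | 4.00 | 0.6 |
| summer | 8.00 | 3.7 |
| summer | 12.0 | 5.6 |
| summer | 15.0 | 6.7 |
| summer | 20.0 | 11.1 |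
| summer | 25.0 | 15.8 |
| dusk | 2.00 | 0.7 |
| dusk | 3.00 | 1.0 |
| dusk | 5.00 | 3.0 |
| dusk | 8.00 | 5.0 |
| dusk | 15.0 | 10.6 |
| dusk | 25.0 | 23.1 |
| noon | 5.00 | 3.7 |
| noon | 10.0 | 10.4 |
| noon | 15.0 | 18.5 |
| noon | 20.0 | 28.4 |
| noon | 25.0 | 37.1 |

(standard deviation of a reading: 0.5 percentage points)

- as a solid, counted per litre of solution: solid substrate
- the analysis behind the earlier runs scatters by 0.5 percentage points, standard deviation
- at the start none of the solid substrate is in solution

* how much product there is at 20 h, in percent of the solid substrate charged
* the change that raises the amount of product at 20 h, in percent of the solid substrate charged most ("none" if none brings more than 2 percentage points) (theta / gamma / epsilon / none)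
* amount of product at 20 h, in percent of the solid substrate charged, after gamma

- theta: doubling the amount of partner, all else as stated
- gamma: doubling the solubility of the solid substrate, all else as stated
- epsilon: doubling the dissolution coefficient of the solid substrate, all else as stated

Work in logarithms. Going from 6 mM to 24 mM of partner multiplies that pace by 1.38, an apparent order in partner of 0.229, as read through the scatter. On a logarithmic axis the flask's 12.0 mM lies midway between those two runs. So I take the flask's late rate r, the slope product keeps once the early slowness is over, as the midpoint of the two logarithms: 0.128 mM h⁻¹.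

The start is slower. The first readings of those runs, which stand close to their scatter, give a midpoint of 0.0275 mM h⁻¹, a factor of 4.65 below r. That slowness adds up to a lag τ, the time at which each late line reaches zero: 7.64 h for summer and 6.52 h for dusk, with midpoint 7.06 h. My reckoning for the flask at 20 h is therefore r(t − τ), which is 13.8 % of the solid substrate charged.

The forecast gives 14 % (range 12.5 % to 15.5 %) and picks gamma with 26.5 % (range 22 % to 30 %), holding that “Raising solubility doubles both the driving force and the dissolved level”.

The flask gives 14.1 %. The best change is gamma, which adds 13 percentage points and reaches 27.5 %, while epsilon adds 8.8 points and theta 2.8 points.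

    starting material + partner → product, rate k1*[starting material]*[partner]^0.5 (k = 3.21 × 10⁻⁴ M⁻⁰·⁵ s⁻¹)
    solid substrate ⇌ starting material, rate k2*(cs2 - [starting material]) while solid is left; crystals form when [starting material] > cs2 (solubility = 3.10 mM, k = 1.52 × 10⁻⁵ s⁻¹)

At 20.0 h the flask makes starting material 1.07 times as fast as it uses it up, each step taken net, down from 1.36 at 9.19 h. The 7.85 % of starting material standing in solution then equals 7.36 h of production at r, beside the lag of 7.06 h. Read at 3.0 d, the same flask holds 60.0 % of product, less than the 69.3 % that r(t − τ) gives.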